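**Retrosynthetic overview**
- The last bond is the amidine C–N bond between the imidazole 2-amino group and C4 of 1-methylparabanic acid. The amino group comes from the imidazole C2–H by lithiation, azide transfer and reduction.
- The CH2 group between imidazole C5 and the phenol ring comes from an ortho-hydroxyaryl ketone, deoxygenated through its aryl carbonate with NaBH4.
- The strategy rests on the phenol ring: C1 carries the acyl (later benzylic) carbon, C2 the OH, C3 and C4 the OMe groups, C5 and C6 hydrogen. It is built by Diels–Alder reaction of a 1,1,2,3-tetraoxygenated buta-1,3-diene with a terminal imidazolyl ynone and aromatisation, which forms C1–C2 and C5–C6.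
- The ynone comes from 4,5-diiodo-1-methylimidazole (C5 formylation, C4 benzylation, ethynylation, oxidation). The diene comes from methyl methoxyacetate (C-acetylation, O-methylation, silylation).
- Only the phenol ring is formed in the route; the imidazole, the anisole ring and the imidazolidinetrione ring are bought.

Key step: step 8

Remark: the target has no stereocentre; the propargylic alcohol, the β-keto ester and the ketal cycloadduct are racemic and lose their stereocentres in later steps, and the enol ether and the diene are used as mixtures of double-bond isomers because these converge.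

Step 1
Reactants: 1 4,5-diiodo-1-methyl-1H-imidazole
Product: 3 4-iodo-1-methyl-1H-imidazole-5-carbaldehyde, via imidazol-5-ylmagnesium chloride 2 (not isolated)
Conditions: i-PrMgCl, THF, −20 °C; DMF, −20 °C → rt; aq. NH4Cl
Reagents that add atoms: N,N-dimethylformamide, CN(C)C=O
Why: Iodine–magnesium exchange of 1-substituted 4,5-diiodoimidazoles is fastest at C5, next to N1, and the Grignard reagent is formylated by DMF (Bouveault-type formylation) while the C4 iodide is kept for step 2.

Step 2
Reactants: 3 4-iodo-1-methyl-1H-imidazole-5-carbaldehyde, 4 2-(4-methoxybenzyl)-4,4,5,5-tetramethyl-1,3,2-dioxaborolane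
Product: 5 4-(4-methoxybenzyl)-1-methyl-1H-imidazole-5-carbaldehyde
Conditions: 4 (1.5 equiv), PdCl2(dppf) (5 mol %), K2CO3, 1,4-dioxane/H2O, 90 °C
Reagents that add atoms: none
Why: Suzuki–Miyaura coupling of the heteroaryl iodide with a benzylic pinacol boronate forms the C4–CH2 bond; a boron donor is chosen because it is inert to the free aldehyde, which a benzylic zinc halide would attack.

Step 3
Reactants: 5 4-(4-methoxybenzyl)-1-methyl-1H-imidazole-5-carbaldehyde
Product: 6 1-[4-(4-methoxybenzyl)-1-methyl-1H-imidazol-5-yl]prop-2-yn-1-ol (racemic)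
Conditions: HC≡CMgBr, THF, 0 °C; aq. NH4Cl
Reagents that add atoms: ethynylmagnesium bromide, C#C[Mg]Br
Why: 1,2-Addition of the ethynyl Grignard reagent to the aldehyde gives the racemic propargylic alcohol, whose stereocentre is removed in step 4.

Step 4
Reactants: 6 1-[4-(4-methoxybenzyl)-1-methyl-1H-imidazol-5-yl]prop-2-yn-1-ol
Product: 7 1-[4-(4-methoxybenzyl)-1-methyl-1H-imidazol-5-yl]prop-2-yn-1-one
Conditions: MnO2, CH2Cl2, rt; filtered, kept cold and used at once
Reagents that add atoms: none
Why: MnO2 oxidises the doubly activated (propargylic and heteroaryl) carbinol to the ynone under neutral heterogeneous conditions that spare the terminal alkyne and the base-sensitive ynone.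

Step 5
Reactants: 8 methyl methoxyacetate
Product: 10 methyl 2-methoxy-3-oxobutanoate (racemic), via lithium ester enolate 9 (not isolated)
Conditions: LiN(i-Pr)2 (2 equiv), 8 (2 equiv), THF, −78 °C; AcCl (1 equiv), −78 °C; aq. NH4Cl
Reagents that add atoms: acetyl chloride, CC(Cl)=O
Why: C-Acylation of the preformed lithium ester enolate with an acid chloride (crossed Claisen-type acylation); the second equivalent of enolate deprotonates the more acidic β-keto ester as it forms and so prevents a second acylation.

Step 6
Reactants: 10 methyl 2-methoxy-3-oxobutanoate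
Product: 11 methyl 2,3-dimethoxybut-2-enoate (mixture of double-bond isomers)
Conditions: HC(OMe)3, H2SO4 (cat.), rt; then distillation
Reagents that add atoms: trimethyl orthoformate, COC(OC)OC
Why: Acid-catalysed ketalisation of the β-keto ester with the orthoformate and loss of methanol on heating give the β-methoxy enoate, an O-methylation free of C-methylation; the double-bond isomers are not separated because all give the same dienolate in step 7.

Step 7
Reactants: 11 methyl 2,3-dimethoxybut-2-enoate
Product: 13 1,2,3-trimethoxy-1-(trimethylsilyloxy)buta-1,3-diene (mixture of geometric isomers), via lithium dienolate 12 (not isolated)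
Conditions: LiN(i-Pr)2, THF, −78 °C; TMSCl, −78 °C → rt; pentane, filtration, distillation under reduced pressure
Reagents that add atoms: chlorotrimethylsilane, C[Si](C)(C)Cl
Why: γ-Deprotonation of the β-methoxy enoate by the lithium amide and O-silylation of the dienolate give the vinylogous silyl ketene acetal, as in the preparation of Brassard-type dienes.

Step 8
Reactants: 7 1-[4-(4-methoxybenzyl)-1-methyl-1H-imidazol-5-yl]prop-2-yn-1-one, 13 1,2,3-trimethoxy-1-(trimethylsilyloxy)buta-1,3-diene
Product: 16 (2-hydroxy-3,4-dimethoxyphenyl)[4-(4-methoxybenzyl)-1-methyl-1H-imidazol-5-yl]methanone, via ketal cycloadduct 14 (not isolated), via aryl trimethylsilyl ether 15 (not isolated)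
Conditions: 13 (2 equiv), toluene, rt → 70 °C; then 1 M HCl, THF, rt; NaHCO3
Reagents that add atoms: none
Why: The electron-rich diene 13 and the electron-poor alkyne of 7 should combine in a normal-electron-demand Diels–Alder reaction (strongly asynchronous, at the limit a Mukaiyama–Michael addition followed by closure onto the oxocarbenium ion) that forms C5–C6 and C1–C2 of the future arene and closes the six-membered carbocycle in a (4+2) mode. Ketal 14 should aromatise by 1,4-elimination of methanol to silyl ether 15, and the acidic work-up cleaves its silicon–oxygen bond to give the phenol, which is hydrogen-bonded to the ortho carbonyl group. The closest known reactions are the benzannulations of 1-alkoxy-1-silyloxybuta-1,3-dienes and of 1,1-dialkoxy-3-silyloxybutadienes with acetylenic ketones and esters, which give ortho-acylphenols and salicylates. No lasting stereocentre is formed, since the ketal carbon of 14 becomes aromatic. The step needs regioselectivity, which the polarisation of both partners secures: the CH2 terminus of 13, activated by the C3 methoxy group and the ketene acetal, bonds to the unsubstituted β-carbon of the ynone, so that the ketal carbon comes to lie next to the acyl-bearing carbon. The imidazole N3 of a second molecule is the one competing nucleophile for the ynone, so 7 is used fresh and the diene in excess.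

Step 9
Reactants: 16 (2-hydroxy-3,4-dimethoxyphenyl)[4-(4-methoxybenzyl)-1-methyl-1H-imidazol-5-yl]methanone
Product: 19 6-{[4-(4-methoxybenzyl)-1-methyl-1H-imidazol-5-yl]methyl}-2,3-dimethoxyphenol, via aryl ethyl carbonate 17 (not isolated), via ortho-quinone methide 18 (not isolated)
Conditions: ClCO2Et, Et3N, THF, 0 °C; filtration; NaBH4, THF/H2O, 0 °C → rt
Reagents that add atoms: none
Why: Deoxygenation of an ortho-hydroxyaryl ketone through its carbonate: hydride reduces the ketone, the ethoxycarbonyl group migrates to the new alkoxide, 1,4-elimination gives the ortho-quinone methide and conjugate hydride addition leaves the benzylic CH2 and the free phenol.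

Step 10
Reactants: 19 6-{[4-(4-methoxybenzyl)-1-methyl-1H-imidazol-5-yl]methyl}-2,3-dimethoxyphenol
Product: 20 5-[2-(tert-butyldimethylsilyloxy)-3,4-dimethoxybenzyl]-4-(4-methoxybenzyl)-1-methyl-1H-imidazole
Conditions: TBSCl, imidazole, DMF, rt
Reagents that add atoms: tert-butyldimethylsilyl chloride, CC(C)(C)[Si](C)(C)Cl
Why: Silylation of the phenol masks the acidic OH, so that one equivalent of base suffices in step 11 and no phenoxide meets the sulfonyl azide.

Step 11
Reactants: 20 5-[2-(tert-butyldimethylsilyloxy)-3,4-dimethoxybenzyl]-4-(4-methoxybenzyl)-1-methyl-1H-imidazole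
Product: 22 2-azido-5-[2-(tert-butyldimethylsilyloxy)-3,4-dimethoxybenzyl]-4-(4-methoxybenzyl)-1-methyl-1H-imidazole, via 2-lithioimidazole 21 (not isolated)
Conditions: n-BuLi, THF, −78 °C; TsN3, −78 °C → rt
Reagents that add atoms: 4-methylbenzenesulfonyl azide, Cc1ccc(cc1)S(=O)(=O)N=[N+]=[N-]
Why: Deprotonation of the 1-methylimidazole at C2, its kinetically most acidic CH, and electrophilic azide transfer from tosyl azide (the triazenyl anion loses p-toluenesulfinate) install the C2 nitrogen, as known for 4,5-dibenzyl-1-methylimidazoles.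

Step 12
Reactants: 22 2-azido-5-[2-(tert-butyldimethylsilyloxy)-3,4-dimethoxybenzyl]-4-(4-methoxybenzyl)-1-methyl-1H-imidazole
Product: 23 6-{[2-azido-4-(4-methoxybenzyl)-1-methyl-1H-imidazol-5-yl]methyl}-2,3-dimethoxyphenol
Conditions: TBAF, AcOH, THF, 0 °C → rt
Reagents that add atoms: none
Why: Fluoride cleaves the aryl silyl ether; acetic acid buffers the phenoxide and the azide is untouched, and desilylation at the azide stage keeps the later aminophenol free of ammonium salts.

Step 13
Reactants: 23 6-{[2-azido-4-(4-methoxybenzyl)-1-methyl-1H-imidazol-5-yl]methyl}-2,3-dimethoxyphenol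
Product: 24 6-{[2-amino-4-(4-methoxybenzyl)-1-methyl-1H-imidazol-5-yl]methyl}-2,3-dimethoxyphenol
Conditions: H2 (1 atm), 10% Pd/C, EtOH, rt
Reagents that add atoms: none
Why: Catalytic hydrogenation reduces the heteroaryl azide to the primary amine with loss of N2 and touches neither the aryl ethers nor the diarylmethane CH2 groups.

Step 14
Reactants: 24 6-{[2-amino-4-(4-methoxybenzyl)-1-methyl-1H-imidazol-5-yl]methyl}-2,3-dimethoxyphenol, 25 1-methylparabanic acid
Product: 27 pyronaamidine, via O-silylated 1-methylparabanic acid 26 (not isolated)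
Conditions: 25, BSA, MeCN, reflux; evaporation; then 24, toluene, reflux; aqueous work-up
Reagents that add atoms: none
Why: O-Silylation of the imide by BSA turns C4 of 1-methylparabanic acid into an electrophilic silyl imidate carbon; the 2-aminoimidazole adds there and the silyloxy group leaves (addition–elimination), which gives the amidine as in the known conversion of naamines into naamidines.

**Compound list**
1 | 4,5-diiodo-1-methyl-1H-imidazole | Cn1cnc(I)c1I | starting material
2 | (4-iodo-1-methyl-1H-imidazol-5-yl)magnesium chloride | Cn1cnc(I)c1[Mg]Cl | intermediate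
3 | 4-iodo-1-methyl-1H-imidazole-5-carbaldehyde | Cn1cnc(I)c1C=O | intermediate
4 | 2-(4-methoxybenzyl)-4,4,5,5-tetramethyl-1,3,2-dioxaborolane | COc1ccc(CB2OC(C)(C)C(C)(C)O2)cc1 | starting material
5 | 4-(4-methoxybenzyl)-1-methyl-1H-imidazole-5-carbaldehyde | COc1ccc(Cc2ncn(C)c2C=O)cc1 | intermediate
6 | 1-[4-(4-methoxybenzyl)-1-methyl-1H-imidazol-5-yl]prop-2-yn-1-ol (racemic) | COc1ccc(Cc2ncn(C)c2C(O)C#C)cc1 | intermediate
7 | 1-[4-(4-methoxybenzyl)-1-methyl-1H-imidazol-5-yl]prop-2-yn-1-one | COc1ccc(Cc2ncn(C)c2C(=O)C#C)cc1 | intermediate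
8 | methyl methoxyacetate | COCC(=O)OC | starting material
9 | lithium 1,2-dimethoxyethen-1-olate | COC=C(OC)O[Li] | intermediate
10 | methyl 2-methoxy-3-oxobutanoate (racemic) | COC(C(C)=O)C(=O)OC | intermediate
11 | methyl 2,3-dimethoxybut-2-enoate (mixture of double-bond isomers) | COC(C)=C(OC)C(=O)OC | intermediate
12 | lithium 1,2,3-trimethoxybuta-1,3-dien-1-olate | C=C(OC)C(OC)=C(OC)O[Li] | intermediate
13 | 1,2,3-trimethoxy-1-(trimethylsilyloxy)buta-1,3-diene (mixture of geometric isomers) | C=C(OC)C(OC)=C(OC)O[Si](C)(C)C | intermediate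
14 | [4-(4-methoxybenzyl)-1-methyl-1H-imidazol-5-yl][4,5,6-trimethoxy-6-(trimethylsilyloxy)cyclohexa-1,4-dien-1-yl]methanone (racemic) | COc1ccc(Cc2ncn(C)c2C(=O)C2=CCC(OC)=C(OC)C2(OC)O[Si](C)(C)C)cc1 | intermediate
15 | [3,4-dimethoxy-2-(trimethylsilyloxy)phenyl][4-(4-methoxybenzyl)-1-methyl-1H-imidazol-5-yl]methanone | COc1ccc(Cc2ncn(C)c2C(=O)c2ccc(OC)c(OC)c2O[Si](C)(C)C)cc1 | intermediate
16 | (2-hydroxy-3,4-dimethoxyphenyl)[4-(4-methoxybenzyl)-1-methyl-1H-imidazol-5-yl]methanone | COc1ccc(Cc2ncn(C)c2C(=O)c2ccc(OC)c(OC)c2O)cc1 | intermediate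
17 | ethyl 6-{[4-(4-methoxybenzyl)-1-methyl-1H-imidazol-5-yl]carbonyl}-2,3-dimethoxyphenyl carbonate | CCOC(=O)Oc1c(OC)c(OC)ccc1C(=O)c1c(Cc2ccc(OC)cc2)ncn1C | intermediate
18 | 6-{[4-(4-methoxybenzyl)-1-methyl-1H-imidazol-5-yl]methylidene}-2,3-dimethoxycyclohexa-2,4-dien-1-one | COC1=C(OC)C(=O)C(=Cc2c(Cc3ccc(OC)cc3)ncn2C)C=C1 | intermediate
19 | 6-{[4-(4-methoxybenzyl)-1-methyl-1H-imidazol-5-yl]methyl}-2,3-dimethoxyphenol | COc1ccc(Cc2ncn(C)c2Cc2ccc(OC)c(OC)c2O)cc1 | intermediate
20 | 5-[2-(tert-butyldimethylsilyloxy)-3,4-dimethoxybenzyl]-4-(4-methoxybenzyl)-1-methyl-1H-imidazole | COc1ccc(Cc2ncn(C)c2Cc2ccc(OC)c(OC)c2O[Si](C)(C)C(C)(C)C)cc1 | intermediate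
21 | {5-[2-(tert-butyldimethylsilyloxy)-3,4-dimethoxybenzyl]-4-(4-methoxybenzyl)-1-methyl-1H-imidazol-2-yl}lithium | COc1ccc(Cc2nc([Li])n(C)c2Cc2ccc(OC)c(OC)c2O[Si](C)(C)C(C)(C)C)cc1 | intermediate
22 | 2-azido-5-[2-(tert-butyldimethylsilyloxy)-3,4-dimethoxybenzyl]-4-(4-methoxybenzyl)-1-methyl-1H-imidazole | COc1ccc(Cc2nc(N=[N+]=[N-])n(C)c2Cc2ccc(OC)c(OC)c2O[Si](C)(C)C(C)(C)C)cc1 | intermediate
23 | 6-{[2-azido-4-(4-methoxybenzyl)-1-methyl-1H-imidazol-5-yl]methyl}-2,3-dimethoxyphenol | COc1ccc(Cc2nc(N=[N+]=[N-])n(C)c2Cc2ccc(OC)c(OC)c2O)cc1 | intermediate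
24 | 6-{[2-amino-4-(4-methoxybenzyl)-1-methyl-1H-imidazol-5-yl]methyl}-2,3-dimethoxyphenol | COc1ccc(Cc2nc(N)n(C)c2Cc2ccc(OC)c(OC)c2O)cc1 | intermediate
25 | 1-methylparabanic acid (1-methylimidazolidine-2,4,5-trione) | CN1C(=O)NC(=O)C1=O | starting material
26 | 1-methyl-4-(trimethylsilyloxy)-1H-imidazole-2,5-dione | CN1C(=O)N=C(O[Si](C)(C)C)C1=O | intermediate
27 | pyronaamidine | COc1ccc(Cc2nc(NC3=NC(=O)N(C)C3=O)n(C)c2Cc2ccc(OC)c(OC)c2O)cc1 | target

**Step count**
Total: 14 steps. Longest linear sequence: 11 steps (steps 1–4 and 8–14); the diene branch (steps 5–7) joins at step 8.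

**Steps most likely to fail**

Step 8. The hydrolytically labile diene may decompose before it reacts. The ynone may be consumed by conjugate addition of the imidazole nitrogen of a second molecule. The ketene acetal may also add through its α-carbon and give an open-chain Michael adduct that cannot close the ring. The fallback sets out from 5 and comes back to the route at 16. 1,2,3-Trimethoxybenzene is lithiated with n-BuLi and TMEDA next to a terminal methoxy group to give 2,3,4-trimethoxyphenyllithium F1. This adds to aldehyde 5 to give [4-(4-methoxybenzyl)-1-methyl-1H-imidazol-5-yl](2,3,4-trimethoxyphenyl)methanol F2. Oxidation with MnO2 gives [4-(4-methoxybenzyl)-1-methyl-1H-imidazol-5-yl](2,3,4-trimethoxyphenyl)methanone F3. BCl3 in CH2Cl2 at low temperature then cleaves only the methoxy group ortho to the carbonyl group, through the boron chelate, and gives 16.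

Step 9. Hydride addition to the hindered, electron-rich diaryl ketone may be slow, so the carbonate may be hydrolysed back to the phenol before the acyl group migrates. The quinone methide may also be trapped by water or phenoxide instead of hydride. The fallback sets out from 16 and comes back at 19. LiAlH4 in THF reduces the ketone to 6-{hydroxy[4-(4-methoxybenzyl)-1-methyl-1H-imidazol-5-yl]methyl}-2,3-dimethoxyphenol F4. Ionic hydrogenation with Et3SiH and CF3CO2H in CH2Cl2 then removes the doubly activated benzylic hydroxyl group and gives 19.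

Step 11. Deprotonation may occur at one of the doubly benzylic CH2 groups instead of C2, possibly followed by silyl migration. The triazene salt may also fail to release the azide. The fallback sets out from 20 and comes back at 22. The amide base TMPMgCl·LiCl in THF magnesiates C2 selectively to give {5-[2-(tert-butyldimethylsilyloxy)-3,4-dimethoxybenzyl]-4-(4-methoxybenzyl)-1-methyl-1H-imidazol-2-yl}magnesium chloride F5. Iodine converts this into 5-[2-(tert-butyldimethylsilyloxy)-3,4-dimethoxybenzyl]-2-iodo-4-(4-methoxybenzyl)-1-methyl-1H-imidazole F6. Copper-catalysed azidation (CuI, L-proline, NaOH, NaN3, DMSO, 60 °C) then gives 22.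

**Further compounds**
F1 | step 8 | 2,3,4-trimethoxyphenyllithium | [Li]c1ccc(OC)c(OC)c1OC
F2 | step 8 | [4-(4-methoxybenzyl)-1-methyl-1H-imidazol-5-yl](2,3,4-trimethoxyphenyl)methanol (racemic) | COc1ccc(Cc2ncn(C)c2C(O)c2ccc(OC)c(OC)c2OC)cc1
F3 | step 8 | [4-(4-methoxybenzyl)-1-methyl-1H-imidazol-5-yl](2,3,4-trimethoxyphenyl)methanone | COc1ccc(Cc2ncn(C)c2C(=O)c2ccc(OC)c(OC)c2OC)cc1
F4 | step 9 | 6-{hydroxy[4-(4-methoxybenzyl)-1-methyl-1H-imidazol-5-yl]methyl}-2,3-dimethoxyphenol (racemic) | COc1ccc(Cc2ncn(C)c2C(O)c2ccc(OC)c(OC)c2O)cc1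
F5 | step 11 | {5-[2-(tert-butyldimethylsilyloxy)-3,4-dimethoxybenzyl]-4-(4-methoxybenzyl)-1-methyl-1H-imidazol-2-yl}magnesium chloride | COc1ccc(Cc2nc([Mg]Cl)n(C)c2Cc2ccc(OC)c(OC)c2O[Si](C)(C)C(C)(C)C)cc1
F6 | step 11 | 5-[2-(tert-butyldimethylsilyloxy)-3,4-dimethoxybenzyl]-2-iodo-4-(4-methoxybenzyl)-1-methyl-1H-imidazole | COc1ccc(Cc2nc(I)n(C)c2Cc2ccc(OC)c(OC)c2O[Si](C)(C)C(C)(C)C)cc1
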